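**Retrosynthetic overview**
1. The only stereocentre (oxindole C3, S) is set last, by ene-reductase reduction of the C3=CH bond of the (Z)-3-(pyrazinonylmethylidene)oxindole 11.
2. 11 is disconnected at the exocyclic C=C (Knoevenagel) into 7-prenyloxindole 10 and pyrazinone aldehyde 7.
3. 10 comes from 7-bromooxindole 8 by Stille allylation, then cross-metathesis of allyl to prenyl.
4. 7 comes from 3-methylpyrazin-2(1H)-one 1 by C5 bromination, O-PMB protection, Br-directed C6 magnesiation/formylation, SNAr Br→OMe and PMB removal.
5. Ring order: no ring is built; the oxindole and pyrazinone rings are both bought preformed and only functionalised.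

Assumption: the SMILES stereocentre reads as (S) at oxindole C3, and an (S)-selective ene-reductase is found by screening a commercial panel; activity on this particular substrate is assumed by analogy, not known.

**Step 1**
Reactants: 1 3-methylpyrazin-2(1H)-one
Product: 2 5-bromo-3-methylpyrazin-2(1H)-one
Conditions: NBS (1.05 equiv), DMF, 0 °C to rt, dark
Reagents that add atoms: N-bromosuccinimide, O=C1CCC(=O)N1Br
Why: Electrophilic aromatic bromination of a pyrazin-2(1H)-one goes to C5 (β-carbon of the N1–C6=C5 enamide) because C3 is blocked by methyl, and polar solvent in the dark suppresses radical attack on the methyl group.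

**Step 2**
Reactants: 2 5-bromo-3-methylpyrazin-2(1H)-one
Product: 3 5-bromo-2-[(4-methoxybenzyl)oxy]-3-methylpyrazine
Conditions: PMBCl (1.2 equiv), Ag2CO3 (0.6 equiv), toluene, 70 °C, dark
Reagents that add atoms: 4-methoxybenzyl chloride, COc1ccc(CCl)cc1
Why: Silver-salt O-alkylation of the ambident lactam in a non-polar solvent gives the lactim (O-PMB) ether, which masks the acidic N–H for the metalation.

**Step 3**
Reactants: 3 5-bromo-2-[(4-methoxybenzyl)oxy]-3-methylpyrazine
Product: 5 3-bromo-6-[(4-methoxybenzyl)oxy]-5-methylpyrazine-2-carbaldehyde, via pyrazinylmagnesium chloride 4 (not isolated)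
Conditions: TMPMgCl·LiCl (1.2 equiv), THF, –40 °C, 1 h; DMF (3 equiv), –40 to 0 °C; aq. NH4Cl
Reagents that add atoms: TMPMgCl·LiCl, CC1(C)CCCC(C)(C)N1[Mg]Cl.[Li+].[Cl-] (MgCl in 4); N,N-dimethylformamide, CN(C)C=O (CHO in 5)
Why: Directed ortho-metalation with the Knochel–Hauser base removes the only ring C–H, which is acidified by the adjacent ring N and C–Br, and the arylmagnesium (stable at –40 °C) is formylated by DMF, the hemiaminal salt releasing the aldehyde on work-up.

**Step 4**
Reactants: 5 3-bromo-6-[(4-methoxybenzyl)oxy]-5-methylpyrazine-2-carbaldehyde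
Product: 6 3-methoxy-6-[(4-methoxybenzyl)oxy]-5-methylpyrazine-2-carbaldehyde
Conditions: NaOMe (1.1 equiv), MeOH/THF, 0 °C to rt
Reagents that add atoms: sodium methoxide, [Na+].[O-]C
Why: Nucleophilic aromatic substitution (SNAr) is fast because the bromide is ortho to the formyl group and α to a ring nitrogen, which take up the Meisenheimer charge, so the PMB ether carbon is not attacked.

**Step 5**
Reactants: 6 3-methoxy-6-[(4-methoxybenzyl)oxy]-5-methylpyrazine-2-carbaldehyde
Product: 7 3-methoxy-5-methyl-6-oxo-1,6-dihydropyrazine-2-carbaldehyde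
Conditions: TFA/CH2Cl2 (1:9), anisole (3 equiv), 0 °C, 30 min
Reagents that add atoms: none
Why: Acidolysis of the PMB lactim ether proceeds through the stabilised PMB cation (trapped by Friedel–Crafts alkylation of anisole) and frees the pyrazinone, while the methyl lactim ether cannot ionise and the aldehyde is inert.

**Step 6**
Reactants: 8 7-bromoindolin-2-one
Product: 9 7-allylindolin-2-one
Conditions: allylSnBu3 (1.3 equiv), Pd(PPh3)4 (5 mol %), DMF, 90 °C
Reagents that add atoms: allyltributylstannane, C=CC[Sn](CCCC)(CCCC)CCCC
Why: Stille coupling under neutral conditions tolerates the free lactam N–H and the acidic C3 methylene, and the symmetric allyl group avoids the linear/branched ambiguity of a direct prenyl transfer.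

**Step 7**
Reactants: 9 7-allylindolin-2-one
Product: 10 7-(3-methylbut-2-en-1-yl)indolin-2-one
Conditions: Grubbs II (3 mol %), 2-methylbut-2-ene/CH2Cl2 (1:2), 40 °C, sealed tube
Reagents that add atoms: 2-methylbut-2-ene, CC=C(C)C
Why: Olefin cross-metathesis of a terminal allylarene with excess 2-methylbut-2-ene gives the trisubstituted prenyl alkene with loss of propene, with no E/Z issue and no effect on the lactam.

**Step 8**
Reactants: 7 3-methoxy-5-methyl-6-oxo-1,6-dihydropyrazine-2-carbaldehyde; 10 7-(3-methylbut-2-en-1-yl)indolin-2-one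
Product: 11 (Z)-3-[(3-methoxy-5-methyl-6-oxo-1,6-dihydropyrazin-2-yl)methylidene]-7-(3-methylbut-2-en-1-yl)indolin-2-one
Conditions: piperidine (0.3 equiv), AcOH (0.3 equiv), EtOH, 78 °C; product filtered after cooling
Reagents that add atoms: none
Why: Knoevenagel condensation at the oxindole C3 methylene under piperidinium acetate catalysis gives the thermodynamic Z alkene, held by an intramolecular hydrogen bond from the pyrazinone N–H to the oxindole C2 carbonyl.

**Step 9**
Reactants: 11 (Z)-3-[(3-methoxy-5-methyl-6-oxo-1,6-dihydropyrazin-2-yl)methylidene]-7-(3-methylbut-2-en-1-yl)indolin-2-one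
Product: 12 Astepyrazinol B [(3S)-3-[(3-methoxy-5-methyl-6-oxo-1,6-dihydropyrazin-2-yl)methyl]-7-(3-methylbut-2-en-1-yl)indolin-2-one]
Conditions: ene-reductase (flavin-dependent Old Yellow Enzyme family, (S)-selective panel hit), NADP+ (1 mol %), i-PrOH (10 % v/v) with NADP-dependent alcohol dehydrogenase for cofactor recycling, KPi buffer pH 6.5, DMSO (10 % v/v), 30 °C, N2, 24 h; EtOAc extraction at pH 6, no base in work-up
Reagents that add atoms: none
Why: Biocatalytic asymmetric conjugate reduction by an ene-reductase: FMNH2 transfers hydride to the exocyclic β-carbon and the active-site tyrosine protonates C3 from the opposite face, so the enzyme selected for the right facial preference fixes C3 as S, the unactivated prenyl alkene is not a substrate, and pH 6.5 keeps the new C3–H from epimerising.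

**Compound list**
1 | 3-methylpyrazin-2(1H)-one | Cc1ncc[nH]c1=O | starting material
2 | 5-bromo-3-methylpyrazin-2(1H)-one | Cc1nc(Br)c[nH]c1=O | intermediate
3 | 5-bromo-2-[(4-methoxybenzyl)oxy]-3-methylpyrazine | Cc1nc(Br)cnc1OCc1ccc(OC)cc1 | intermediate
4 | {3-bromo-6-[(4-methoxybenzyl)oxy]-5-methylpyrazin-2-yl}magnesium chloride | Cc1nc(Br)c([Mg]Cl)nc1OCc1ccc(OC)cc1 | intermediate (not isolated)
5 | 3-bromo-6-[(4-methoxybenzyl)oxy]-5-methylpyrazine-2-carbaldehyde | O=Cc1nc(OCc2ccc(OC)cc2)c(C)nc1Br | intermediate
6 | 3-methoxy-6-[(4-methoxybenzyl)oxy]-5-methylpyrazine-2-carbaldehyde | O=Cc1nc(OCc2ccc(OC)cc2)c(C)nc1OC | intermediate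
7 | 3-methoxy-5-methyl-6-oxo-1,6-dihydropyrazine-2-carbaldehyde | O=Cc1[nH]c(=O)c(C)nc1OC | intermediate
8 | 7-bromoindolin-2-one | O=C1Cc2cccc(Br)c2N1 | starting material
9 | 7-allylindolin-2-one | C=CCc1cccc2c1NC(=O)C2 | intermediate
10 | 7-(3-methylbut-2-en-1-yl)indolin-2-one | CC(C)=CCc1cccc2c1NC(=O)C2 | intermediate
11 | (Z)-3-[(3-methoxy-5-methyl-6-oxo-1,6-dihydropyrazin-2-yl)methylidene]-7-(3-methylbut-2-en-1-yl)indolin-2-one | O=C1Nc2c(CC=C(C)C)cccc2/C1=C/c1[nH]c(=O)c(C)nc1OC | intermediate
12 | Astepyrazinol B, (3S)-3-[(3-methoxy-5-methyl-6-oxo-1,6-dihydropyrazin-2-yl)methyl]-7-(3-methylbut-2-en-1-yl)indolin-2-one | COc1nc(C)c(=O)[nH]c1C[C@@H]1C(=O)Nc2c(CC=C(C)C)cccc21 | target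

**Totals**
Total step count: 9. Longest linear sequence: 7 steps (steps 1, 2, 3, 4, 5, 8, 9); the oxindole branch is 2 steps (6, 7).

**Three steps most likely to fail, with fallbacks**

Step 3 (magnesiation/formylation of 3). The risk is lateral metalation of the methyl group or halogen migration. The fallback sets out from 3 and inverts the order of C–O and C–C bond formation. Pd-catalysed C–O coupling with methanol (tBuBrettPhos Pd G3, Cs2CO3, MeOH, dioxane, 60 °C) gives 5-methoxy-2-[(4-methoxybenzyl)oxy]-3-methylpyrazine F1. Its methoxy group then directs ortho-lithiation of the single ring C–H (LiTMP, THF, –78 °C, short contact), and a DMF quench gives the aldehyde directly. The route is rejoined at 6, with steps 3 and 4 replaced.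

Step 8 (Knoevenagel with the N–H acidic aldehyde 7). The risk is that 7 reacts sluggishly because its amidate is a deactivated electrophile. The fallback sets out from 6 and 10 and keeps the PMB group through the condensation. Piperidine in EtOH at 78 °C gives (E)-3-({3-methoxy-6-[(4-methoxybenzyl)oxy]-5-methylpyrazin-2-yl}methylidene)-7-(3-methylbut-2-en-1-yl)indolin-2-one F2. Brief TFA/anisole/CH2Cl2 at 0 °C then removes PMB; the prenyl group tolerates cold dilute acid, and the alkene equilibrates to the hydrogen-bonded Z form. The route is rejoined at 11, with step 5 skipped.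

Step 9 (ene-reductase reduction). The risk is that no panel enzyme accepts this bulky, poorly soluble substrate or gives high ee. The fallback sets out from 11 and uses chemical asymmetric catalysis instead. Rh-catalysed asymmetric hydrogenation is run with [Rh(cod)2]BF4 and a chiral ferrocenyl bisphosphine–thiourea ligand (the enantiomer of the ligand that gives S), H2 (30 bar), CH2Cl2/i-PrOH, 25 °C. The thiourea hydrogen-bonds the lactam, and the cationic Rh–bisphosphine does not reduce the unfunctionalised trisubstituted prenyl alkene. It arrives directly at 12 and makes no new compound (F0).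

**Further compounds**
F1 | step 3 | 5-methoxy-2-[(4-methoxybenzyl)oxy]-3-methylpyrazine | Cc1nc(OC)cnc1OCc1ccc(OC)cc1
F2 | step 8 | (E)-3-({3-methoxy-6-[(4-methoxybenzyl)oxy]-5-methylpyrazin-2-yl}methylidene)-7-(3-methylbut-2-en-1-yl)indolin-2-one | O=C1Nc2c(CC=C(C)C)cccc2/C1=C\c1nc(OCc2ccc(OC)cc2)c(C)nc1OC
F0 | step 9 | none | none
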